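**Plan**

The target ring is numbered C1 (carries CH2OBz), C2 (=CH), C3, C4 (OH), C5 (OBz), C6 (OH).

1. Retrosynthesis: take CH2OBz back to a formyl group, then cut ring bond C1–C6. The C1=C2 alkene with the C6 carbinol on C1, inside the only carbocycle, is a Morita–Baylis–Hillman retron and opens to an acyclic hept-2-enedial. That is cut at its C2=C3 bond (cross-metathesis) to a hex-5-enal, which comes from zinc fragmentation of a 6-iodo-mannoside.
2. Forward: methyl α-D-mannopyranoside → 3,4-butane diacetal → 6-iodide → 2-O-benzoate → ring-opened hex-5-enal → hept-2-enedial → carbocycle (the only skeletal ring, closed last) → CH2OBz → diacetal removal.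
3. Stereochemistry: target C3, C4, C5 are C4, C3, C2 of D-mannose. C6 is set in the ring closure, under control of the rigid trans-fused diacetal and the axial C5 benzoate.
4. Oxygen differentiation: the diacetal hides the trans O3/O4 pair of the mannoside, so its only free secondary hydroxyl (O2) takes the benzoate that ends on C5 and is carried through.

Key step: step 6

Remark: the phosphine-bound zwitterions of step 6 are catalytic intermediates and are not numbered as compounds.

**Route**

Step 1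
Reactants: 1 methyl α-D-mannopyranoside
Product: 2 methyl 3,4-O-[(2S,3S)-2,3-dimethoxybutane-2,3-diyl]-α-D-mannopyranoside
Conditions: butane-2,3-dione, HC(OMe)3, CSA (cat.), MeOH, reflux
Reagents that add atoms: butane-2,3-dione CC(=O)C(C)=O; trimethyl orthoformate COC(OC)OC
Why: Acid-catalysed butane-2,3-diacetal formation should pick the trans-diequatorial 3,4-diol over the cis 2,3-pair, because only the trans-fused dioxane places both methoxy groups axial (anomeric effect), which also fixes the two acetal centres as S,S.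

Step 2
Reactants: 2 methyl 3,4-O-[(2S,3S)-2,3-dimethoxybutane-2,3-diyl]-α-D-mannopyranoside
Product: 3 methyl 6-deoxy-6-iodo-3,4-O-[(2S,3S)-2,3-dimethoxybutane-2,3-diyl]-α-D-mannopyranoside
Conditions: I2, PPh3, imidazole, THF, 60 °C
Reagents that add atoms: iodine II
Why: Appel-type (Garegg–Samuelsson) iodination should take place only at the primary 6-OH, the axial secondary 2-OH being much slower.

Step 3
Reactants: 3 methyl 6-deoxy-6-iodo-3,4-O-[(2S,3S)-2,3-dimethoxybutane-2,3-diyl]-α-D-mannopyranoside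
Product: 4 methyl 2-O-benzoyl-6-deoxy-6-iodo-3,4-O-[(2S,3S)-2,3-dimethoxybutane-2,3-diyl]-α-D-mannopyranoside
Conditions: BzCl, pyridine, DMAP (cat.), CH2Cl2, 0 °C to rt
Reagents that add atoms: benzoyl chloride O=C(Cl)c1ccccc1
Why: Acylation of the single remaining hydroxyl (O2) places the benzoate on the oxygen that becomes O–C5 of the target.

Step 4
Reactants: 4 methyl 2-O-benzoyl-6-deoxy-6-iodo-3,4-O-[(2S,3S)-2,3-dimethoxybutane-2,3-diyl]-α-D-mannopyranoside
Product: 5 2-O-benzoyl-5,6-dideoxy-3,4-O-[(2S,3S)-2,3-dimethoxybutane-2,3-diyl]-aldehydo-D-lyxo-hex-5-enose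
Conditions: activated Zn dust, THF/H2O 4:1, sonication, 40 °C; crude aldehyde used after a short silica pad
Reagents that add atoms: none
Why: Bernet–Vasella reductive fragmentation (zinc insertion into C–I, β-elimination of the ring oxygen, collapse of the hemiacetal with loss of methoxide) should give the hex-5-enal without touching C2–C4.

Step 5
Reactants: 5 2-O-benzoyl-5,6-dideoxy-3,4-O-[(2S,3S)-2,3-dimethoxybutane-2,3-diyl]-aldehydo-D-lyxo-hex-5-enose; 6 (E)-but-2-enal (crotonaldehyde)
Product: 7 (2E,4R,5S,6S)-6-benzoyloxy-4,5-O-[(2S,3S)-2,3-dimethoxybutane-2,3-diyl]-4,5-dihydroxyhept-2-enedial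
Conditions: Hoveyda–Grubbs II (5 mol%), crotonaldehyde (5 equiv), CH2Cl2, 40 °C
Reagents that add atoms: none
Why: Olefin cross-metathesis of the terminal allylic-ether alkene with an enal partner should give the E-enal under thermodynamic control, the free aldehyde being tolerated by the ruthenium carbene.

Step 6
Reactants: 7 (2E,4R,5S,6S)-6-benzoyloxy-4,5-O-[(2S,3S)-2,3-dimethoxybutane-2,3-diyl]-4,5-dihydroxyhept-2-enedial
Product: 8 (3R,4S,5R,6S)-5-benzoyloxy-6-hydroxy-3,4-O-[(2S,3S)-2,3-dimethoxybutane-2,3-diyl]-3,4-dihydroxycyclohex-1-ene-1-carbaldehyde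
Conditions: PMe3 (0.3 equiv), t-AmOH/THF, 0.02 M, 0 °C to rt
Reagents that add atoms: none
Why: Trimethylphosphine adds to C3 of the enal, the resulting phosphonium enolate attacks the tethered C7 aldehyde through its α-carbon, and proton transfer followed by E1cB loss of the phosphine restores the ring C1=C2 double bond. The closest known reaction type is the phosphine-catalysed intramolecular Morita–Baylis–Hillman cyclisation of enal- or enone-tethered aldehydes to 6-hydroxycyclohex-1-ene carbonyl compounds. The carbocycle closes in a 6-(enolexo)-exo-trig aldol mode. The new C6 stereocentre is controlled by the trans-fused diacetal ring, which holds O3 and O4 equatorial and therefore the C5 benzoate axial: the aldehyde oxygen should take the pseudoaxial site, anti to the C5–O dipole and clear of A(1,2) strain with the enolate, giving the 5,6-trans (6S) alcohol. The step needs conjugate addition of the phosphine to the enal in preference to intermolecular Rauhut–Currier coupling, and no enolisation of the α-benzoyloxy aldehyde; high dilution, the weakly basic phosphine and the protic co-solvent should secure this, and reversibility of the aldol step should let any cis adduct return to the more stable trans-diaxial one.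

Step 7
Reactants: 8 (3R,4S,5R,6S)-5-benzoyloxy-6-hydroxy-3,4-O-[(2S,3S)-2,3-dimethoxybutane-2,3-diyl]-3,4-dihydroxycyclohex-1-ene-1-carbaldehyde
Product: 9 (3R,4S,5R,6S)-5-benzoyloxy-6-hydroxy-1-(hydroxymethyl)-3,4-O-[(2S,3S)-2,3-dimethoxybutane-2,3-diyl]cyclohex-1-ene-3,4-diol
Conditions: NaBH4, CeCl3·7H2O, MeOH, −40 °C
Reagents that add atoms: none
Why: Luche reduction should reduce the enal 1,2 to the primary allylic alcohol while the benzoate survives at low temperature; no stereocentre is formed, and the trans-diaxial C5-OBz/C6-OH arrangement disfavours acyl migration.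

Step 8
Reactants: 9 (3R,4S,5R,6S)-5-benzoyloxy-6-hydroxy-1-(hydroxymethyl)-3,4-O-[(2S,3S)-2,3-dimethoxybutane-2,3-diyl]cyclohex-1-ene-3,4-diol
Product: 10 [(3R,4S,5R,6S)-5-benzoyloxy-6-hydroxy-3,4-O-[(2S,3S)-2,3-dimethoxybutane-2,3-diyl]-3,4-dihydroxycyclohex-1-en-1-yl]methyl benzoate
Conditions: BzCl (1.05 equiv), 2,4,6-collidine, CH2Cl2, −40 to −10 °C
Reagents that add atoms: benzoyl chloride O=C(Cl)c1ccccc1
Why: Kinetic acylation should favour the unhindered primary allylic hydroxyl over the pseudoaxial secondary C6 hydroxyl, which is flanked by the axial C5 benzoate and the ring substituent.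

Step 9
Reactants: 10 [(3R,4S,5R,6S)-5-benzoyloxy-6-hydroxy-3,4-O-[(2S,3S)-2,3-dimethoxybutane-2,3-diyl]-3,4-dihydroxycyclohex-1-en-1-yl]methyl benzoate
Product: 11 [(3R,4S,5R,6S)-5-benzoyloxy-3,4,6-trihydroxycyclohex-1-en-1-yl]methyl benzoate (target)
Conditions: TFA/H2O 9:1, 0 °C to rt, short contact time; toluene co-evaporation
Reagents that add atoms: none
Why: Acid hydrolysis of the butane diacetal should free the trans 3,4-diol while both benzoates, stable to aqueous acid, stay in place.

**Compound list**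

1 | methyl α-D-mannopyranoside | CO[C@@H]1[C@@H](O)[C@@H](O)[C@H](O)[C@@H](CO)O1 | starting material
2 | methyl 3,4-O-[(2S,3S)-2,3-dimethoxybutane-2,3-diyl]-α-D-mannopyranoside | CO[C@@H]1[C@@H](O)[C@H]2O[C@](C)(OC)[C@@](C)(OC)O[C@@H]2[C@@H](CO)O1 | intermediate
3 | methyl 6-deoxy-6-iodo-3,4-O-[(2S,3S)-2,3-dimethoxybutane-2,3-diyl]-α-D-mannopyranoside | CO[C@@H]1[C@@H](O)[C@H]2O[C@](C)(OC)[C@@](C)(OC)O[C@@H]2[C@@H](CI)O1 | intermediate
4 | methyl 2-O-benzoyl-6-deoxy-6-iodo-3,4-O-[(2S,3S)-2,3-dimethoxybutane-2,3-diyl]-α-D-mannopyranoside | CO[C@@H]1[C@@H](OC(=O)c3ccccc3)[C@H]2O[C@](C)(OC)[C@@](C)(OC)O[C@@H]2[C@@H](CI)O1 | intermediate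
5 | 2-O-benzoyl-5,6-dideoxy-3,4-O-[(2S,3S)-2,3-dimethoxybutane-2,3-diyl]-aldehydo-D-lyxo-hex-5-enose | O=C[C@@H](OC(=O)c1ccccc1)[C@H]2O[C@](C)(OC)[C@@](C)(OC)O[C@@H]2C=C | intermediate
6 | (E)-but-2-enal (crotonaldehyde) | C/C=C/C=O | starting material
7 | (2E,4R,5S,6S)-6-benzoyloxy-4,5-O-[(2S,3S)-2,3-dimethoxybutane-2,3-diyl]-4,5-dihydroxyhept-2-enedial | O=C[C@@H](OC(=O)c1ccccc1)[C@H]2O[C@](C)(OC)[C@@](C)(OC)O[C@@H]2/C=C/C=O | intermediate
8 | (3R,4S,5R,6S)-5-benzoyloxy-6-hydroxy-3,4-O-[(2S,3S)-2,3-dimethoxybutane-2,3-diyl]-3,4-dihydroxycyclohex-1-ene-1-carbaldehyde | O=CC1=C[C@H]2O[C@](C)(OC)[C@@](C)(OC)O[C@@H]2[C@H](OC(=O)c3ccccc3)[C@H]1O | intermediate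
9 | (3R,4S,5R,6S)-5-benzoyloxy-6-hydroxy-1-(hydroxymethyl)-3,4-O-[(2S,3S)-2,3-dimethoxybutane-2,3-diyl]cyclohex-1-ene-3,4-diol | OCC1=C[C@H]2O[C@](C)(OC)[C@@](C)(OC)O[C@@H]2[C@H](OC(=O)c3ccccc3)[C@H]1O | intermediate
10 | [(3R,4S,5R,6S)-5-benzoyloxy-6-hydroxy-3,4-O-[(2S,3S)-2,3-dimethoxybutane-2,3-diyl]-3,4-dihydroxycyclohex-1-en-1-yl]methyl benzoate | O=C(OCC1=C[C@H]2O[C@](C)(OC)[C@@](C)(OC)O[C@@H]2[C@H](OC(=O)c3ccccc3)[C@H]1O)c1ccccc1 | intermediate
11 | [(3R,4S,5R,6S)-5-benzoyloxy-3,4,6-trihydroxycyclohex-1-en-1-yl]methyl benzoate | O=C(OCC1=C[C@@H](O)[C@H](O)[C@H](OC(=O)c2ccccc2)[C@H]1O)c1ccccc1 | target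

**Summary**

Total step count: 9. Longest linear sequence: 9 steps (1 → 11).

Steps most likely to fail:

Step 6. The ring closure may suffer from poor facial selectivity at C6, from loss of the C3 acetal oxygen out of the phosphonium intermediate (ylide-driven β-elimination), or from oligomerisation by intermolecular Rauhut–Currier addition. The fallback sets out from 7 and comes back at 8. Lithium benzeneselenolate (PhSeH, n-BuLi, THF, −78 °C) should add to the enal, and the lithium enolate should close onto the C7 aldehyde at low temperature to give the 2-(phenylselanyl) aldol adduct F1 (configuration at C3–C6 as in 8, C1/C2 epimers). Oxidation with H2O2/pyridine in CH2Cl2 at 0 °C and selenoxide syn-elimination toward the C1 hydrogen should then return 8.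

Step 5. Turnover at the hindered allylic-ether alkene may be slow, so that self-metathesis of crotonaldehyde dominates and the α-benzoyloxy aldehyde erodes on prolonged heating. The fallback sets out from 5 and comes back at 10, bypassing 7–9 and closing the ring by metathesis instead. Nozaki–Hiyama–Kishi coupling of 5 with 2-bromoallyl benzoate (CrCl2, cat. NiCl2, DMF, rt) should give (3S,4R,5S,6R)-2-(benzoyloxymethyl)-3-hydroxy-5,6-O-[(2S,3S)-2,3-dimethoxybutane-2,3-diyl]-5,6-dihydroxyocta-1,7-dien-4-yl benzoate F2. The C3 epimers would have to be separated, and the Felkin-type epimer may well predominate. Ring-closing metathesis of F2 (Grubbs II, CH2Cl2, 40 °C) should give 10.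

Step 8. The secondary C6 hydroxyl may be over-acylated, or benzoyl groups may scramble between the two free hydroxyls. The fallback sets out from 8 and comes back at 11. Silylation of the C6 hydroxyl (TESOTf, 2,6-lutidine, CH2Cl2, −78 °C) should give the 6-O-triethylsilyl ether of 8 F3. Luche reduction should give the 6-O-triethylsilyl ether of 9 F4, and exhaustive benzoylation of the only free hydroxyl (BzCl, pyridine, DMAP) should give the 6-O-triethylsilyl ether of 10 F5. Aqueous TFA should then remove the silyl ether and the diacetal together to give 11.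

Further compounds
F1 | step 6 | 5-benzoyloxy-6-hydroxy-3,4-O-[(2S,3S)-2,3-dimethoxybutane-2,3-diyl]-3,4-dihydroxy-2-(phenylselanyl)cyclohexane-1-carbaldehyde (C3–C6 as in 8, C1/C2 epimers) | O=CC1C([Se]c4ccccc4)[C@H]2O[C@](C)(OC)[C@@](C)(OC)O[C@@H]2[C@H](OC(=O)c3ccccc3)[C@H]1O
F2 | step 5 | (3S,4R,5S,6R)-2-(benzoyloxymethyl)-3-hydroxy-5,6-O-[(2S,3S)-2,3-dimethoxybutane-2,3-diyl]-5,6-dihydroxyocta-1,7-dien-4-yl benzoate | C=C(COC(=O)c3ccccc3)[C@H](O)[C@@H](OC(=O)c1ccccc1)[C@H]2O[C@](C)(OC)[C@@](C)(OC)O[C@@H]2C=C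
F3 | step 8 | 6-O-triethylsilyl ether of 8 | O=CC1=C[C@H]2O[C@](C)(OC)[C@@](C)(OC)O[C@@H]2[C@H](OC(=O)c3ccccc3)[C@H]1O[Si](CC)(CC)CC
F4 | step 8 | 6-O-triethylsilyl ether of 9 | OCC1=C[C@H]2O[C@](C)(OC)[C@@](C)(OC)O[C@@H]2[C@H](OC(=O)c3ccccc3)[C@H]1O[Si](CC)(CC)CC
F5 | step 8 | 6-O-triethylsilyl ether of 10 | O=C(OCC1=C[C@H]2O[C@](C)(OC)[C@@](C)(OC)O[C@@H]2[C@H](OC(=O)c3ccccc3)[C@H]1O[Si](CC)(CC)CC)c1ccccc1
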